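Slowness is the first thing these readings show: target creeps up while the dose is still going in. The question is how far the last of the dose gets by the time the flask is read.

| setting | summer | spring | midnight | eta | theta |
|---|---|---|---|---|---|
| starting material | 0.050 M (fed, over 30 h) | 0.20 M (fed, over 30 h) | 0.10 M (fed, over 30 h) | 0.10 M (fed, over 20 h) | 0.10 M (fed, over 30 h) |
| partner | 0.80 equiv | 0.80 equiv | 0.40 equiv | 0.800 equiv | 0.800 equiv |
| protic impurity | 0.050 M | 0.050 M | 0.050 M | 0.0500 M | 0.0500 M |
| capture agent | 0.030 M | 0.030 M | 0.030 M | 0.0300 M | 0.0300 M |
| temperature | −15 °C | 0 °C | −15 °C |  |  |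
| remark | run made earlier; the fed solution adds 0.25 times the starting volume | run made earlier; the fed solution adds 0.25 times the starting volume | run made earlier; the fed solution adds 0.25 times the starting volume | at −10 °C throughout; the fed solution adds 0.25 times the starting volume | at −10 °C until 6.0 h, from then on at 10 °C; the fed solution adds 0.25 times the starting volume |
| time |  |  |  | 30 h | 30 h |

| run | time / h | target / % |
|---|---|---|
| summer | 3.00 | 0.1 |
| summer | 6.00 | 0.1 |
| summer | 10.0 | 1.4 |
| summer | 12.0 | 2.3 |
| summer | 15.0 | 3.2 |
| summer | 20.0 | 5.8 |
| spring | 0.833 | 0.1 |
| spring | 2.50 | 0.9 |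
| spring | 4.00 | 2.5 |
| spring | 6.00 | 5.9 |
| spring | 10.0 | 11.3 |
| spring | 12.0 | 14.1 |
| midnight | 1.50 | 0 |
| midnight | 5.00 | 0.3 |
| midnight | 8.00 | 1.2 |
| midnight | 12.0 | 1.4 |
| midnight | 20.0 | 6.3 |

(standard deviation of a reading: 0.3 percentage points)

- amounts are per litre of the starting volume; all of the dose is in the solution fed
- the earlier runs were read with a standard deviation of 0.3 percentage points
- on the list of suspects stand: starting material -> side product; partner + intermediate A -> target; starting material <-> intermediate B; starting material + protic impurity -> quenched substrate; starting material <-> intermediate A; capture agent + intermediate A -> trapped intermediate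
- percentages count the whole charge, also what has not yet gone in

- the flask that ends with the higher amount of target, in percent of the starting material charged, or "neither" when 2 percentage points or less lies between them (eta / theta / neither)
- final target, as a percentage of the starting material charged, in eta
- final target, as a percentage of the starting material charged, in theta

1. On the suspect list, target comes after two steps in series: starting material to intermediate A, then intermediate A with partner. In the first hours of a steady feed, before consumption counts, starting material grows as t, intermediate A as t² and target as t³, so early target/t³ carries the product of the two stage rates.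

2. Summer and midnight share c(partner) and read 5.8 % and 6.3 % at 20.0 h, so the percentages do not follow the charge. Spring at 2.50 h against summer at 10.0 h, the first reading of each clear of the scatter, gives a clock factor, the mean speed-up per stage, of 6.41. This is a reading, and the spring point carries 0.3 percentage points of scatter.

3. Spring's late line climbs 1.37 % h⁻¹. Against the dose that is a selectivity of 41.0 %. The line trails the dose by 1.68 h: this is the hold-up time, the hours a fed molecule spends in the pipe before it counts as target.

4. I take the partner step as pseudo-first-order, so a fourfold c(partner) acts on one stage of two and gives a factor of 2 in the clock; the rest of the factor I give to temperature. Stretched this way, the hold-up is 5.18 h in eta and 1.09 h in theta at its second temperature.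

5. I assume spring's selectivity holds in both flasks and compute the correction. Eta's feed stops at 20 h, and a hold-up of 5.18 h ends inside its 30 h, so I read eta at the full 41.0 %. Theta, read as its feed ends, gives 39.5 %. The gap is inside the margin, so I say neither.

6. The forecast says theta, with 21 % for eta and 29 % for theta: “Both more partner and more warmth therefore help.” It parts from me on both yields and on the choice.

The flasks give 36.1 % in eta and 42.2 % in theta, so theta leads by 6.1 points, beyond the margin, and my neither fails.

    starting material → side product (k = 1.70 × 10⁻⁵ s⁻¹, Ea = 81.0 kJ mol⁻¹)
    partner + intermediate A → target (k = 9.60 × 10⁻⁴ M⁻¹ s⁻¹, Ea = 45.0 kJ mol⁻¹)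
    starting material ⇌ intermediate B (K = 43.0, k = 3.90 × 10⁻⁶ s⁻¹, Ea = 84.0 kJ mol⁻¹, ΔH = 2.00 kJ mol⁻¹)
    starting material + protic impurity → quenched substrate (k = 5.70 × 10⁻⁵ M⁻¹ s⁻¹, Ea = 63.0 kJ mol⁻¹)
    starting material ⇌ intermediate A (K = 45.0, k = 2.10 × 10⁻⁵ s⁻¹, Ea = 81.0 kJ mol⁻¹, ΔH = −27.0 kJ mol⁻¹)
    capture agent + intermediate A → trapped intermediate (k = 1.60 × 10⁻⁵ M⁻¹ s⁻¹, Ea = 58.0 kJ mol⁻¹)
    (constants at −10 °C)

Counted as starting material plus intermediate A over the dose rate, the hold-up is 8.22 h in eta at 20.0 h and 1.05 h in theta at 15.0 h, against the 5.18 h and 1.09 h stretched from spring's 1.68 h, so eta's is longer than its stretched value, theta's lies close to its own, and eta's is longer than theta's. At 30.0 h eta still holds 14.2 % of its charge as starting material plus intermediate A, and theta holds 4.78 %.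

The earlier runs and the new flask are calculated for an exercise, and the scatter is random.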